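The data were generated by integration with constants of no real substance; scatter was added.

I had to say which species would hold the most of the charged substrate after 2.0 min in spring and in autumn, and how much of it. Substrate is what I tracked, so I kept a ledger of it.

| flask | substrate | temperature | remark | time |
|---|---|---|---|---|
| birch | 0.25 M | 95 °C | run made earlier |  |
| larch | 0.38 M | 110 °C | run made earlier |  |
| spring | 0.50 M | 100 °C |  | 2.0 min |
| autumn | 0.50 M | 120 °C |  | 2.0 min |

birch run (percent of the substrate charged)

| time / min | target / % | substrate / % | intermediate / % | isomer of the product / % |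
|---|---|---|---|---|
| 0.200 | 0 | 101 | 5 | 2 |
| 0.333 | 0 | 96 | 3 | 0 |
| 0.417 | 0 | 99 | 4 | 0 |
| 0.667 | 2 | 97 | 3 | 0 |
| 1.00 | 1 | 92 | 8 | 0 |
| 1.50 | 2 | 88 | 7 | 1 |
| 2.50 | 6 | 84 | 10 | 0 |

larch run (percent of the substrate charged)

| time / s | target / % | substrate / % | intermediate / % | isomer of the product / % |
|---|---|---|---|---|
| 10.0 | 0 | 98 | 6 | 0 |
| 12.0 | 0 | 95 | 4 | 0 |
| 15.0 | 2 | 91 | 4 | 1 |
| 25.0 | 2 | 86 | 9 | 0 |
| 40.0 | 5 | 80 | 13 | 0 |
| 60.0 | 9 | 74 | 17 | 0 |
| 90.0 | 22 | 66 | 18 | 0 |

(standard deviation of a reading: 1.5 percentage points)

* which of these there is most of at the end, counted by the substrate in it, spring (substrate / target / intermediate / isomer of the product)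
* which of these there is most of at the end, counted by the substrate in it, autumn (substrate / target / intermediate / isomer of the product)
* final amount of the leader among these, as a percentage of the substrate charged, in spring
* final amount of the leader among these, as a percentage of the substrate charged, in autumn



Step 1, the two ends. Birch kept 84% of its substrate after 2.50 min, and larch kept 66% after 90.0 s. I took the loss as first order and read a loss constant, the share of the remaining substrate leaving per minute (the first-order rate constant). It read 0.0697 min⁻¹ for birch and 0.277 min⁻¹ for larch, both carrying the scatter of the readings. I assumed the charge did not matter, although the two runs differ in charge as well as temperature.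

Step 2, the join. I let each degree multiply the constant by the same factor. That gave the loss constant of spring, 0.110 min⁻¹, and 0.695 min⁻¹ for autumn, an extrapolation past larch. Substrate left is then the exponential of minus constant times time.

Step 3, the spring ledger. Substrate left stood at 80.2%, more than the 19.8% in all the other entries together, so I put substrate in the lead.

Step 4, the autumn ledger. Substrate left stood at 24.9%. I booked intermediate at the last larch reading, 18%, and isomer at its last larch reading, 0%. Target took the rest, 57.1%, and led.

Step 5, the forecast. It gave substrate at 71% in spring and target at 57% in autumn, holding that “larch fits second order better”. Its spring figure stood lower than mine.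

Step 6, the result. Spring ended with substrate leading at 77.9%, and autumn with target leading at 55.6%.

    substrate ⇌ intermediate (K = 1.93, k = 0.00220 s⁻¹, Ea = 115 kJ mol⁻¹, ΔH = −54.0 kJ mol⁻¹)
    intermediate → target (k = 0.00812 s⁻¹, Ea = 93.0 kJ mol⁻¹)
    target ⇌ isomer of the product (K = 0.770, k = 2.16 × 10⁻⁴ s⁻¹, Ea = 107 kJ mol⁻¹, ΔH = −21.0 kJ mol⁻¹)
    (constants at 100 °C)

The loss constant had given 80.2% substrate left in spring, and the flask held 78%. I applied the same constant to the spring flask left until 8.0 min, which gave 41.5% substrate left. That flask held 39% substrate, and target stood at 47.2%, more than the substrate.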